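All runs were computed from invented constants, and the scatter is random.

A small charge of Spx, 0.46 mM in the flask, has to sort Sbt from its mirror image Sbt2 with Ptn.

| setting | red | grey | amber | flask |
|---|---|---|---|---|
| Sbt | 23 mM | 23 mM | 23 mM | 23 mM |
| Sbt2 | 23 mM | 23 mM | 23 mM | 23 mM |
| Ptn | 17 mM | 69 mM | 34.5 mM | 34.5 mM |
| Spx | 0.46 mM | 0.46 mM | 0.23 mM | 0.46 mM |
| remark | run made earlier | run made earlier | run made earlier |  |
| time |  |  |  | 8.0 h |

| run | time / h | Sbt / % | Sbt2 / % | Pdt / % |
|---|---|---|---|---|
| red | 1.50 | 49.8 | 51.5 | 0 |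
| red | 3.00 | 48.8 | 50.5 | 0 |
| red | 5.00 | 46.1 | 51.8 | 2.1 |
| red | 6.00 | 47.2 | 51.0 | 2.1 |
| red | 8.00 | 43.7 | 52.2 | 5.8 |
| grey | 0.667 | 49.5 | 49.5 | 0.3 |
| grey | 2.00 | 48.5 | 48.6 | 2.0 |
| grey | 4.00 | 44.9 | 50.5 | 6.5 |
| grey | 6.00 | 38.0 | 49.9 | 13.3 |
| grey | 8.00 | 32.5 | 48.3 | 17.5 |
| amber | 1.50 | 49.8 | 48.7 | 0 |
| amber | 3.00 | 50.0 | 50.8 | 2.6 |
| amber | 5.00 | 48.5 | 50.1 | 1.2 |
| amber | 6.00 | 46.9 | 50.5 | 5.2 |
| amber | 8.00 | 43.1 | 49.9 | 5.5 |

(readings scatter by 1 percentage point)

- Ctl is single-handed; Sbt and Sbt2 are mirror images of each other, charged as a racemate, each of them at the stated concentration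
- the earlier runs were read with a standard deviation of 1 percentage point
- an excess is the difference of the two amounts in percent of their sum
- an excess is below zero if the other one leads

1. part of the Sbt and Sbt2 charged together that has reacted at 8.0 h
2. excess of Pdt over Pdt2 in the product at 8.0 h
3. excess of Sbt2 over Sbt among what is left of the two at 8.0 h

We build the flask one step at a time. First comes the main step alone: Sbt and Ptn give Pdt over the catalyst, and we take its rate as proportional to [Sbt], [Ptn] and the catalyst. In this flask Sbt is charged in a smaller amount than Ptn, so we write the balance of Sbt. With [Ptn] taken as nearly constant the loss is pseudo-first-order, and at a fixed time the log of Sbt charged over Sbt left grows with the dose, [Spx][Ptn] as charged. Red and amber have about equal doses and read 5.8 % and 5.5 % of Pdt, which fits. We pool red, grey and amber at 8.0 h, counting Sbt lost as Pdt gained. That gives 0.0141 /mM² for G, the log of Sbt charged over Sbt left divided by the dose. From G and the dose of the flask we reckon that 79.9 % of its Sbt stays at 8.0 h, so we expect Pdt at 10.0 % of the Sbt and Sbt2 together charged.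

Next we add the side step, Sbt2 to Pdt2. From 4.00 h on, grey reads Sbt2 on average 0.43 percentage points below its charge, against a mean Pdt of 12.4 %. That ratio, 0.0349, is a rough reading, since a single reading scatters by 1 point, and its inverse stands in for the selectivity factor. So we reckon the part reacted, c, at 10.4 %, the excess of Pdt, eP, at 93.3 % and the excess of Sbt2, eS, at 10.8 %.

Then comes the rest. Grey reads a gain of 2.0 % in its first 2.00 h, yet 6.8 points between 4.00 h and 6.00 h, so its start is slow. G was read at 8.0 h after the start, the time asked of the flask, so we take this slow start as already inside it. Counted from Pdt, Ptn spent is 15.7 % of its charge in red and 11.7 % in grey, and we reckon 13.8 % in the flask. Our numbers stay.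

The forecast gives c 11 %, eP 90 % and eS 11 %, with the remark “Red and amber have the same catalyst × Ptn product”.

The flask gives c 10.0 %, eP 92.5 % and eS 10.3 %.

    Ctl → Zet (k = 0.0640 /h)
    Spx → Ctl (k = 0.170 /h)
    Ptn + Ctl + Sbt → Ctl + Pdt (k = 4800 /M²/h)
    Ptn + Ctl + Sbt2 → Ctl + Pdt2 (k = 170 /M²/h)

At 8.00 h Ctl makes up 55.0 % of the catalyst charged in the flask, beside 25.7 % Spx and 19.4 % Zet, and the flask charged with 0.28 mM of Spx holds the same 55.0 % of Ctl, in percent of its own smaller charge. Put into G, the dose of that second flask gives 87.2 % of its Sbt left. That flask keeps 87 %.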